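## Retrosynthetic overview

1. Ring C is formed last, by Algar–Flynn–Oyamada oxidation of the chalcone from ring A acetophenone 28 and ring B aldehyde 24. The 8-(1,1-dimethylallyl) group then comes from a Claisen shift of the 7-O-prenyl ether, and two MOM ethers are removed at the end.
2. The strategy rests on the pattern of ring B: the C5' hydroxyl sits next to the chroman oxygen carbon C4' and meta to C1', with C6'–H between C5' and C1'. This is the pattern left when a ketene carbon (C5') closes onto the oxygen-bearing alkene carbon (C4') of a 2,2-dimethyl-3,4-dihydro-2H-pyran and the dienone enolises.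
3. The dienylketene is generated from half-ester 16 with Ac2O/NaOAc. The ester at C1', the prenyl group at C2' and the C3'–C4' pyran fusion are fixed by the open chain and its E geometry.
4. 16 is assembled with defined geometry by Suzuki–Miyaura coupling of E enol tosylate 14 (from an acylsuccinate) with dihydropyranyl boronate 6. A Stobbe condensation on the corresponding β,γ-unsaturated vinylogous-ester ketone would be lost to enolisation and double-bond migration.
5. Ring order: dihydropyran (hetero-Diels–Alder), then ring B (electrocyclization, which completes the chroman), then ring C (oxidative cyclisation); ring A is bought.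

Key step: step 9

Remark: the target has no stereocentre, so the only stereochemical element to control is the E geometry of the tetrasubstituted alkene in 14–16; racemic transient intermediates are drawn as one enantiomer.

## Route

Step 1
Reactants: 1 acrolein; 2 isobutene
Product: 3 2,2-dimethyl-3,4-dihydro-2H-pyran
Conditions: neat (excess 2), hydroquinone (cat.), autoclave, 190 °C
Reagents that add atoms: none
Why: Thermal inverse-demand hetero-Diels–Alder reaction of the enal as 1-oxadiene with the electron-rich 1,1-disubstituted alkene should place oxygen on the more substituted alkene carbon and so give the 2,2-dimethyl dihydropyran, with no stereocentre formed.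

Step 2
Reactants: 3 2,2-dimethyl-3,4-dihydro-2H-pyran
Product: 5 5-bromo-2,2-dimethyl-3,4-dihydro-2H-pyran, via trans-dibromide 4 (not isolated)
Conditions: Br2, CH2Cl2, −78 °C; then Et3N, −78 °C to rt
Reagents that add atoms: bromine, BrBr
Why: Electrophilic bromine addition to the enol ether followed by amine-induced loss of HBr through the oxocarbenium ion (the anomeric bromide leaves, H5 is removed) is the standard bromination–dehydrobromination route to 5-bromo-3,4-dihydro-2H-pyrans.

Step 3
Reactants: 5 5-bromo-2,2-dimethyl-3,4-dihydro-2H-pyran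
Product: 6 2-(2,2-dimethyl-3,4-dihydro-2H-pyran-5-yl)-4,4,5,5-tetramethyl-1,3,2-dioxaborolane
Conditions: B2pin2, PdCl2(PPh3)2 (3 mol %), PPh3, KOPh, toluene, 50 °C
Reagents that add atoms: bis(pinacolato)diboron, CC1(C)OB(OC1(C)C)B1OC(C)(C)C(C)(C)O1
Why: Miyaura borylation of an alkenyl bromide with KOPh as base should give the alkenyl boronate without passing through the β-alkoxyvinyl-lithium, which would ring-open by β-elimination.

Step 4
Reactants: 7 4-methylpent-3-enoic acid; 8 potassium methyl malonate
Product: 11 methyl 6-methyl-3-oxohept-5-enoate, via acyl imidazolide 9 (not isolated), via acylmalonic half-ester 10 (not isolated)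
Conditions: 7, CDI, THF, rt; then 8, MgCl2, Et3N, MeCN/THF, rt to 40 °C; dilute HCl work-up
Reagents that add atoms: none
Why: C-acylation of the magnesium enolate of a malonic half-ester by an acyl imidazolide with decarboxylation (a Claisen-type condensation under near-neutral conditions) should give the β-keto ester without moving the β,γ-double bond into conjugation.

Step 5
Reactants: 11 methyl 6-methyl-3-oxohept-5-enoate; 12 methyl bromoacetate
Product: 13 dimethyl 2-(4-methylpent-3-enoyl)butanedioate (racemic)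
Conditions: K2CO3, acetone, rt (1.0 equiv of 12)
Reagents that add atoms: none
Why: The doubly activated C2–H is by far the most acidic, so K2CO3-mediated SN2 alkylation with the bromoacetate should occur there and leave the allylic C4 methylene untouched; the new stereocentre is racemic and is removed in step 6.

Step 6
Reactants: 13 dimethyl 2-(4-methylpent-3-enoyl)butanedioate
Product: 14 dimethyl (2E)-2-[4-methyl-1-(4-methylphenylsulfonyloxy)pent-3-en-1-ylidene]butanedioate (tosyloxy group cis to CH2CO2Me)
Conditions: TsCl, Me2N(CH2)6NMe2, MeCN, −10 to 0 °C; chromatography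
Reagents that add atoms: 4-methylbenzenesulfonyl chloride, Cc1ccc(cc1)S(Cl)(=O)=O
Why: O-sulfonylation of the non-chelated ammonium enolate of an α-substituted β-keto ester with TsCl and a tertiary diamine is expected to give mainly the E enol tosylate (tosyloxy trans to CO2Me), the geometry needed later for ring closure, and any Z isomer is removed by chromatography.

Step 7
Reactants: 14 E enol tosylate; 6 dihydropyranyl boronate
Product: 15 dimethyl (2E)-2-[1-(2,2-dimethyl-3,4-dihydro-2H-pyran-5-yl)-4-methylpent-3-en-1-ylidene]butanedioate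
Conditions: Pd(OAc)2 (3 mol %), SPhos, K3PO4, THF/H2O, 50 °C
Reagents that add atoms: none
Why: Suzuki–Miyaura coupling of a β-keto ester enol tosylate with an alkenyl boronate proceeds with retention at both partners, so the dihydropyranyl group should take the place of the tosyloxy group cis to CH2CO2Me.

Step 8
Reactants: 15 diester
Product: 16 (3E)-4-(2,2-dimethyl-3,4-dihydro-2H-pyran-5-yl)-3-(methoxycarbonyl)-7-methylocta-3,6-dienoic acid
Conditions: LiOH (1.1 equiv), THF/H2O, 0 °C; then cold 0.5 M HCl to pH 4, extract, use at once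
Reagents that add atoms: lithium hydroxide, [Li+].[OH-]
Why: Saponification should be selective for the unhindered, non-conjugated CH2CO2Me ester because the other ester is conjugated and sits on a tetrasubstituted alkene, the same site selectivity that relates alkylidenesuccinic diesters to their Stobbe half-esters.

Step 9
Reactants: 16 half-ester
Product: 21 methyl 8-acetoxy-2,2-dimethyl-5-(3-methylbut-2-enyl)chroman-6-carboxylate, via mixed anhydride 17 (not isolated), via dienylketene 18 (not isolated), via cyclohexadienone 19 (not isolated), via phenol 20 (not isolated)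
Conditions: Ac2O, NaOAc (anhydrous), 120 °C, N2
Reagents that add atoms: acetic anhydride, CC(=O)OC(C)=O
Why: Proposed new method: acetate-induced loss of acetic acid from mixed anhydride 17 should give dienylketene 18, whose ketene C=C, tetrasubstituted C3=C4 alkene and dihydropyran C5=C6 enol ether form a cis-hexatriene, and thermal disrotatory 6π electrocyclization then joins the ketene carbon (future C5') to the oxygen-bearing enol ether carbon (future C4'), closing the six-membered ring B as cyclohexadienone 19, which enolises by loss of the C8a hydrogen to phenol 20 and is acetylated. The closest known reaction is the Ac2O/NaOAc cyclisation of Stobbe-type arylidene- and hetarylidene-succinic half-esters to acetoxy arene esters, including closures onto the heteroatom-bearing C2 of 3-furyl, 3-thienyl and 3-indolyl groups; what is new is a non-aromatic enol ether as the terminating alkene. The closure is expected to be easy because dienylketene electrocyclizations have low barriers, no aromatic sextet has to be broken in the dihydropyran, and the sequence is driven by aromatisation of ring B. The only stereocentre formed (C8a of 19) is destroyed by the enolisation, so none has to be controlled. The selectivity needed is the site of closure: the E geometry of 16, fixed in steps 6 and 7, holds the dihydropyranyl group cis and the prenyl group trans to the ketene arm, so only C6 of the enol ether can reach the ketene carbon and a [2+2] or ene reaction with the prenyl alkene is excluded. NaOAc buffers the acetic acid that is formed, so the enol ether and the prenyl alkene should survive until the ring has closed.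

Step 10
Reactants: 21 aryl acetate
Product: 20 methyl 8-hydroxy-2,2-dimethyl-5-(3-methylbut-2-enyl)chroman-6-carboxylate
Conditions: K2CO3 (cat.), MeOH, 0 °C to rt
Reagents that add atoms: none
Why: Base-catalysed transesterification cleaves the aryl acetate far faster than the hindered methyl benzoate.

Step 11
Reactants: 20 phenol
Product: 22 methyl 8-(methoxymethoxy)-2,2-dimethyl-5-(3-methylbut-2-enyl)chroman-6-carboxylate
Conditions: MOMCl, iPr2NEt, CH2Cl2, 0 °C to rt
Reagents that add atoms: chloromethyl methyl ether, COCCl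
Why: Williamson-type alkylation of the phenol with MOMCl and a hindered amine gives the MOM ether, which is stable to hydride, base and alkaline peroxide in the following steps.

Step 12
Reactants: 22 MOM-protected ester
Product: 23 [8-(methoxymethoxy)-2,2-dimethyl-5-(3-methylbut-2-enyl)chroman-6-yl]methanol
Conditions: iBu2AlH (2.5 equiv), CH2Cl2, −78 to 0 °C; aq. KNaC4H4O6 (potassium sodium tartrate)
Reagents that add atoms: none
Why: Hydride reduction of the benzoate with iBu2AlH gives the benzylic alcohol and leaves the MOM ether and both alkenes untouched.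

Step 13
Reactants: 23 benzylic alcohol
Product: 24 8-(methoxymethoxy)-2,2-dimethyl-5-(3-methylbut-2-enyl)chroman-6-carbaldehyde
Conditions: MnO2, CH2Cl2, rt
Reagents that add atoms: none
Why: MnO2 oxidises the benzylic alcohol selectively to the aldehyde without over-oxidation and without touching the prenyl alkene.

Step 14
Reactants: 25 1-(2,4,6-trihydroxyphenyl)ethanone; 26 3-methylbut-2-enyl bromide
Product: 27 1-[2,6-dihydroxy-4-(3-methylbut-2-enyloxy)phenyl]ethanone
Conditions: K2CO3, acetone, rt (1.0 equiv of 26)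
Reagents that add atoms: none
Why: The 4-OH, the only hydroxyl not hydrogen-bonded to the acetyl group and the most acidic, should be O-alkylated first by the allylic bromide under K2CO3 in acetone (Williamson etherification).

Step 15
Reactants: 27 4-O-prenyl ketone
Product: 28 1-[2-hydroxy-6-(methoxymethoxy)-4-(3-methylbut-2-enyloxy)phenyl]ethanone
Conditions: MOMCl (1.05 equiv), iPr2NEt, CH2Cl2, 0 °C
Reagents that add atoms: chloromethyl methyl ether, COCCl
Why: The two hydroxyls are equivalent and, once the first MOM ether is formed, the remaining one is strongly chelated to the ketone, so mono-protection should be clean.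

Step 16
Reactants: 28 ring A ketone; 24 ring B aldehyde
Product: 30 (2E)-1-[2-hydroxy-6-(methoxymethoxy)-4-(3-methylbut-2-enyloxy)phenyl]-3-[8-(methoxymethoxy)-2,2-dimethyl-5-(3-methylbut-2-enyl)chroman-6-yl]prop-2-en-1-one, via aldol adduct 29 (not isolated)
Conditions: KOH, EtOH/H2O, rt
Reagents that add atoms: none
Why: Claisen–Schmidt condensation of the acetophenone enolate with the non-enolisable aldehyde and E1cB loss of water from aldol 29 should give the E chalcone, the more stable geometry.

Step 17
Reactants: 30 chalcone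
Product: 32 3-hydroxy-5-(methoxymethoxy)-2-[8-(methoxymethoxy)-2,2-dimethyl-5-(3-methylbut-2-enyl)chroman-6-yl]-7-(3-methylbut-2-enyloxy)-4H-chromen-4-one, via trans-dihydroflavonol 31 (not isolated)
Conditions: 30% aq. H2O2, NaOH, MeOH/THF, 0 °C to rt
Reagents that add atoms: hydrogen peroxide, OO
Why: In the Algar–Flynn–Oyamada oxidation alkaline hydrogen peroxide attacks the enone, the 2'-phenoxide closes ring C to trans-dihydroflavonol 31 and excess peroxide dehydrogenates it to the flavonol, while the isolated prenyl alkenes are inert to nucleophilic peroxide and the stereocentres of 31 are lost in the product.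

Step 18
Reactants: 32 7-O-prenyl flavonol
Product: 34 3,7-dihydroxy-5-(methoxymethoxy)-2-[8-(methoxymethoxy)-2,2-dimethyl-5-(3-methylbut-2-enyl)chroman-6-yl]-8-(2-methylbut-3-en-2-yl)-4H-chromen-4-one, via ortho-dienone 33 (not isolated)
Conditions: PhNEt2, 190 °C, sealed tube, N2
Reagents that add atoms: none
Why: Aromatic Claisen rearrangement ([3,3]) of the 7-O-prenyl ether delivers the inverted 1,1-dimethylallyl group to an ortho carbon and should prefer C8 over C6, because in a chromone whose 5-oxygen is not chelated the C7–C8 bond has the higher double-bond character and C6 is crowded by the 5-OMOM group, after which dienone 33 enolises to the 7-phenol.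

Step 19
Reactants: 34 bis-MOM ether
Product: 35 Broussoflavonol E, 3,5,7-trihydroxy-2-[8-hydroxy-2,2-dimethyl-5-(3-methylbut-2-enyl)chroman-6-yl]-8-(2-methylbut-3-en-2-yl)-4H-chromen-4-one
Conditions: HCl (1 M), MeOH/H2O, rt to 40 °C
Reagents that add atoms: none
Why: Acid-catalysed acetal exchange with methanol removes both MOM ethers (the 5-O-MOM next to the carbonyl fastest) under conditions mild enough for the prenyl and 1,1-dimethylallyl alkenes.

## Compound list

1 | acrolein (prop-2-enal) | C=CC=O | starting material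
2 | isobutene (2-methylpropene) | CC(C)=C | starting material
3 | 2,2-dimethyl-3,4-dihydro-2H-pyran | CC1(C)CCC=CO1 | intermediate
4 | trans-2,3-dibromo-6,6-dimethyltetrahydro-2H-pyran (C5,C6-dibromide of 3; racemic) | Br[C@@H]1CCC(C)(C)O[C@H]1Br | intermediate (not isolated)
5 | 5-bromo-2,2-dimethyl-3,4-dihydro-2H-pyran | CC1(C)CCC(Br)=CO1 | intermediate
6 | 2-(2,2-dimethyl-3,4-dihydro-2H-pyran-5-yl)-4,4,5,5-tetramethyl-1,3,2-dioxaborolane | CC1(C)CCC(B2OC(C)(C)C(C)(C)O2)=CO1 | intermediate
7 | 4-methylpent-3-enoic acid | CC(C)=CCC(=O)O | starting material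
8 | potassium methyl malonate (potassium 3-methoxy-3-oxopropanoate) | COC(=O)CC(=O)[O-].[K+] | starting material
9 | 1-(imidazol-1-yl)-4-methylpent-3-en-1-one | CC(C)=CCC(=O)n1ccnc1 | intermediate (not isolated)
10 | 2-(methoxycarbonyl)-6-methyl-3-oxohept-5-enoic acid (formed as its magnesium salt; racemic) | COC(=O)C(C(=O)O)C(=O)CC=C(C)C | intermediate (not isolated)
11 | methyl 6-methyl-3-oxohept-5-enoate | COC(=O)CC(=O)CC=C(C)C | intermediate
12 | methyl bromoacetate | COC(=O)CBr | starting material
13 | dimethyl 2-(4-methylpent-3-enoyl)butanedioate (racemic) | COC(=O)CC(C(=O)OC)C(=O)CC=C(C)C | intermediate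
14 | dimethyl (2E)-2-[4-methyl-1-(4-methylphenylsulfonyloxy)pent-3-en-1-ylidene]butanedioate | COC(=O)C/C(C(=O)OC)=C(/CC=C(C)C)OS(=O)(=O)c1ccc(C)cc1 | intermediate
15 | dimethyl (2E)-2-[1-(2,2-dimethyl-3,4-dihydro-2H-pyran-5-yl)-4-methylpent-3-en-1-ylidene]butanedioate | COC(=O)C/C(C(=O)OC)=C(/CC=C(C)C)C1=COC(C)(C)CC1 | intermediate
16 | (3E)-4-(2,2-dimethyl-3,4-dihydro-2H-pyran-5-yl)-3-(methoxycarbonyl)-7-methylocta-3,6-dienoic acid | OC(=O)C/C(C(=O)OC)=C(/CC=C(C)C)C1=COC(C)(C)CC1 | intermediate (key-step precursor)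
17 | acetic (3E)-4-(2,2-dimethyl-3,4-dihydro-2H-pyran-5-yl)-3-(methoxycarbonyl)-7-methylocta-3,6-dienoic anhydride | CC(=O)OC(=O)C/C(C(=O)OC)=C(/CC=C(C)C)C1=COC(C)(C)CC1 | intermediate (not isolated)
18 | methyl (2E)-3-(2,2-dimethyl-3,4-dihydro-2H-pyran-5-yl)-6-methyl-2-(2-oxoethenyl)hepta-2,5-dienoate | O=C=C/C(C(=O)OC)=C(/CC=C(C)C)C1=COC(C)(C)CC1 | intermediate (not isolated)
19 | methyl 2,2-dimethyl-5-(3-methylbut-2-enyl)-8-oxo-3,4,8,8a-tetrahydro-2H-chromene-6-carboxylate (racemic) | O=C1C=C(C(=O)OC)C(CC=C(C)C)=C2CCC(C)(C)OC12 | intermediate (not isolated)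
20 | methyl 8-hydroxy-2,2-dimethyl-5-(3-methylbut-2-enyl)chroman-6-carboxylate | COC(=O)c1cc(O)c2c(c1CC=C(C)C)CCC(C)(C)O2 | intermediate (transient in step 9, isolated in step 10)
21 | methyl 8-acetoxy-2,2-dimethyl-5-(3-methylbut-2-enyl)chroman-6-carboxylate | COC(=O)c1cc(OC(C)=O)c2c(c1CC=C(C)C)CCC(C)(C)O2 | intermediate (key-step product)
22 | methyl 8-(methoxymethoxy)-2,2-dimethyl-5-(3-methylbut-2-enyl)chroman-6-carboxylate | COC(=O)c1cc(OCOC)c2c(c1CC=C(C)C)CCC(C)(C)O2 | intermediate
23 | [8-(methoxymethoxy)-2,2-dimethyl-5-(3-methylbut-2-enyl)chroman-6-yl]methanol | OCc1cc(OCOC)c2c(c1CC=C(C)C)CCC(C)(C)O2 | intermediate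
24 | 8-(methoxymethoxy)-2,2-dimethyl-5-(3-methylbut-2-enyl)chroman-6-carbaldehyde | O=Cc1cc(OCOC)c2c(c1CC=C(C)C)CCC(C)(C)O2 | intermediate
25 | 1-(2,4,6-trihydroxyphenyl)ethanone | CC(=O)c1c(O)cc(O)cc1O | starting material
26 | 3-methylbut-2-enyl bromide (prenyl bromide) | CC(C)=CCBr | starting material
27 | 1-[2,6-dihydroxy-4-(3-methylbut-2-enyloxy)phenyl]ethanone | CC(=O)c1c(O)cc(OCC=C(C)C)cc1O | intermediate
28 | 1-[2-hydroxy-6-(methoxymethoxy)-4-(3-methylbut-2-enyloxy)phenyl]ethanone | CC(=O)c1c(O)cc(OCC=C(C)C)cc1OCOC | intermediate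
29 | 3-hydroxy-1-[2-hydroxy-6-(methoxymethoxy)-4-(3-methylbut-2-enyloxy)phenyl]-3-[8-(methoxymethoxy)-2,2-dimethyl-5-(3-methylbut-2-enyl)chroman-6-yl]propan-1-one (racemic) | COCOc1cc(OCC=C(C)C)cc(O)c1C(=O)CC(O)c1cc(OCOC)c2c(c1CC=C(C)C)CCC(C)(C)O2 | intermediate (not isolated)
30 | (2E)-1-[2-hydroxy-6-(methoxymethoxy)-4-(3-methylbut-2-enyloxy)phenyl]-3-[8-(methoxymethoxy)-2,2-dimethyl-5-(3-methylbut-2-enyl)chroman-6-yl]prop-2-en-1-one | COCOc1cc(OCC=C(C)C)cc(O)c1C(=O)/C=C/c1cc(OCOC)c2c(c1CC=C(C)C)CCC(C)(C)O2 | intermediate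
31 | trans-3-hydroxy-5-(methoxymethoxy)-2-[8-(methoxymethoxy)-2,2-dimethyl-5-(3-methylbut-2-enyl)chroman-6-yl]-7-(3-methylbut-2-enyloxy)chroman-4-one (racemic, 2,3-trans) | O[C@@H]1C(=O)c2c(OCOC)cc(OCC=C(C)C)cc2O[C@H]1c1cc(OCOC)c2c(c1CC=C(C)C)CCC(C)(C)O2 | intermediate (not isolated)
32 | 3-hydroxy-5-(methoxymethoxy)-2-[8-(methoxymethoxy)-2,2-dimethyl-5-(3-methylbut-2-enyl)chroman-6-yl]-7-(3-methylbut-2-enyloxy)-4H-chromen-4-one | CC(C)=CCOc1cc(OCOC)c2c(=O)c(O)c(-c3cc(OCOC)c4c(c3CC=C(C)C)CCC(C)(C)O4)oc2c1 | intermediate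
33 | 3-hydroxy-5-(methoxymethoxy)-2-[8-(methoxymethoxy)-2,2-dimethyl-5-(3-methylbut-2-enyl)chroman-6-yl]-8-(2-methylbut-3-en-2-yl)-8H-chromene-4,7-dione (racemic) | C=CC(C)(C)C1C(=O)C=C(OCOC)C2=C1OC(=C(O)C2=O)c1cc(OCOC)c2c(c1CC=C(C)C)CCC(C)(C)O2 | intermediate (not isolated)
34 | 3,7-dihydroxy-5-(methoxymethoxy)-2-[8-(methoxymethoxy)-2,2-dimethyl-5-(3-methylbut-2-enyl)chroman-6-yl]-8-(2-methylbut-3-en-2-yl)-4H-chromen-4-one | C=CC(C)(C)c1c(O)cc(OCOC)c2c(=O)c(O)c(-c3cc(OCOC)c4c(c3CC=C(C)C)CCC(C)(C)O4)oc12 | intermediate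
35 | Broussoflavonol E | C=CC(C)(C)c1c(O)cc(O)c2c(=O)c(O)c(-c3cc(O)c4c(c3CC=C(C)C)CCC(C)(C)O4)oc12 | target

## Step count

Total steps: 19 (steps 1–13 to aldehyde 24, of which steps 1–3 make boronate 6; steps 14–15 to ketone 28; steps 16–19 after convergence).
Longest linear sequence: 14 steps (steps 4–13 and 16–19; the branch through steps 1–3 and 7–13 is equally long).

## Steps most likely to fail

**Step 9 (Proposed new method).** The dienylketene may fail to close onto the oxygen-bearing enol ether carbon, or the enol ether may be consumed by acetic acid addition or C-acetylation before the ketene forms, so that no benzene ring results. The fallback uses known aromatic chemistry on a bought benzene ring. It sets out from 3-methylbut-2-enyl bromide 26 and from commercial 6-bromovanillin (2-bromo-4-hydroxy-5-methoxybenzaldehyde, COc1cc(C=O)c(Br)cc1O, not a compound of the route), and it comes back at aldehyde 24, replacing steps 1–13. BBr3 (CH2Cl2, −78 to 0 °C) demethylates 6-bromovanillin to 2-bromo-4,5-dihydroxybenzaldehyde F1. The more acidic 4-OH, para to the aldehyde, is alkylated with 3-chloro-3-methylbut-1-yne (DBU, cat. CuCl2, MeCN, 0 °C) to 2-bromo-5-hydroxy-4-(2-methylbut-3-yn-2-yloxy)benzaldehyde F2, and the remaining phenol is protected (MOMCl, iPr2NEt) as 2-bromo-5-(methoxymethoxy)-4-(2-methylbut-3-yn-2-yloxy)benzaldehyde F3. Heating F3 (PhNEt2, 180 °C) should bring about the propargyl Claisen rearrangement, 1,5-hydrogen shift and oxa-6π closure at the only free ortho carbon, giving 5-bromo-8-(methoxymethoxy)-2,2-dimethyl-2H-chromene-6-carbaldehyde F4. Its cis-disubstituted alkene is hydrogenated with H2 and RhCl(PPh3)3 (benzene/EtOH, rt), which leaves the aryl bromide and the aldehyde, to give 5-bromo-8-(methoxymethoxy)-2,2-dimethylchroman-6-carbaldehyde F5. Bromide 26 is converted with Mg and Bu3SnCl (THF) into tributyl(3-methylbut-2-enyl)stannane F6, and Stille coupling of F5 with F6 (Pd(PPh3)4, DMF, 90 °C) places the linear prenyl group at C5 and gives 24.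

**Step 17.** The hydroperoxide adduct may close through the α-carbon to a five-membered ring and give an aurone, a course favoured by the 6'-substituent on ring A and by the ortho-substituted ring B; the dehydrogenation may also stop short. The fallback is an acylation route that sets out from ester 22 and ketone 28 and comes back at flavonol 32. LiOH (THF/MeOH/H2O, 50 °C) turns 22 into 8-(methoxymethoxy)-2,2-dimethyl-5-(3-methylbut-2-enyl)chroman-6-carboxylic acid F7, which is esterified with the free phenol of 28 (EDC·HCl, DMAP, CH2Cl2) to 2-acetyl-3-(methoxymethoxy)-5-(3-methylbut-2-enyloxy)phenyl 8-(methoxymethoxy)-2,2-dimethyl-5-(3-methylbut-2-enyl)chroman-6-carboxylate F8. DBU in pyridine at 90 °C should effect the Baker–Venkataraman acyl shift to 1-[2-hydroxy-6-(methoxymethoxy)-4-(3-methylbut-2-enyloxy)phenyl]-3-[8-(methoxymethoxy)-2,2-dimethyl-5-(3-methylbut-2-enyl)chroman-6-yl]propane-1,3-dione F9 and its cyclodehydration to 5-(methoxymethoxy)-2-[8-(methoxymethoxy)-2,2-dimethyl-5-(3-methylbut-2-enyl)chroman-6-yl]-7-(3-methylbut-2-enyloxy)-4H-chromen-4-one F10. Deprotonation at C3 with LiN(iPr)2 (THF, −78 °C) and trapping with B(OMe)3 gives dimethyl {5-(methoxymethoxy)-2-[8-(methoxymethoxy)-2,2-dimethyl-5-(3-methylbut-2-enyl)chroman-6-yl]-7-(3-methylbut-2-enyloxy)-4-oxo-4H-chromen-3-yl}boronate F11, and oxidation of the carbon–boron bond with H2O2/NaOH gives 32.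

**Step 18.** Site selectivity between C8 and C6 may be poor, and the ortho-(1,1-dimethylallyl)phenol may react further at this temperature (cyclisation onto the 7-OH, abnormal Claisen rearrangement). The fallback carries out the rearrangement before ring C exists, where symmetry removes the site problem. It sets out from ketone 27 (with aldehyde 24) and comes back at target 35. Heating 27 (PhNEt2, 170 °C) should give 1-[2,4,6-trihydroxy-3-(2-methylbut-3-en-2-yl)phenyl]ethanone F12, since both ortho carbons of 27 are equivalent. MOMCl (2.2 equiv) and iPr2NEt protect the 4-OH and the less hindered 6-OH and leave the chelated 2-OH beside the tert-alkyl group, giving 1-[2-hydroxy-4,6-bis(methoxymethoxy)-3-(2-methylbut-3-en-2-yl)phenyl]ethanone F13. Claisen–Schmidt condensation with 24 (KOH, EtOH) gives (2E)-1-[2-hydroxy-4,6-bis(methoxymethoxy)-3-(2-methylbut-3-en-2-yl)phenyl]-3-[8-(methoxymethoxy)-2,2-dimethyl-5-(3-methylbut-2-enyl)chroman-6-yl]prop-2-en-1-one F14. Algar–Flynn–Oyamada oxidation (H2O2, NaOH, MeOH) closes ring C through the 2'-OH, which puts the 1,1-dimethylallyl group at C8, and gives 3-hydroxy-5,7-bis(methoxymethoxy)-2-[8-(methoxymethoxy)-2,2-dimethyl-5-(3-methylbut-2-enyl)chroman-6-yl]-8-(2-methylbut-3-en-2-yl)-4H-chromen-4-one F15. Removal of the three MOM ethers under the conditions of step 19 gives 35.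

## Further compounds

F1 | step 9 | 2-bromo-4,5-dihydroxybenzaldehyde | O=Cc1cc(O)c(O)cc1Br
F2 | step 9 | 2-bromo-5-hydroxy-4-(2-methylbut-3-yn-2-yloxy)benzaldehyde | O=Cc1cc(O)c(OC(C)(C)C#C)cc1Br
F3 | step 9 | 2-bromo-5-(methoxymethoxy)-4-(2-methylbut-3-yn-2-yloxy)benzaldehyde | O=Cc1cc(OCOC)c(OC(C)(C)C#C)cc1Br
F4 | step 9 | 5-bromo-8-(methoxymethoxy)-2,2-dimethyl-2H-chromene-6-carbaldehyde | O=Cc1cc(OCOC)c2OC(C)(C)C=Cc2c1Br
F5 | step 9 | 5-bromo-8-(methoxymethoxy)-2,2-dimethylchroman-6-carbaldehyde | O=Cc1cc(OCOC)c2OC(C)(C)CCc2c1Br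
F6 | step 9 | tributyl(3-methylbut-2-enyl)stannane | CCCC[Sn](CCCC)(CCCC)CC=C(C)C
F7 | step 17 | 8-(methoxymethoxy)-2,2-dimethyl-5-(3-methylbut-2-enyl)chroman-6-carboxylic acid | OC(=O)c1cc(OCOC)c2c(c1CC=C(C)C)CCC(C)(C)O2
F8 | step 17 | 2-acetyl-3-(methoxymethoxy)-5-(3-methylbut-2-enyloxy)phenyl 8-(methoxymethoxy)-2,2-dimethyl-5-(3-methylbut-2-enyl)chroman-6-carboxylate | CC(=O)c1c(OC(=O)c2cc(OCOC)c3c(c2CC=C(C)C)CCC(C)(C)O3)cc(OCC=C(C)C)cc1OCOC
F9 | step 17 | 1-[2-hydroxy-6-(methoxymethoxy)-4-(3-methylbut-2-enyloxy)phenyl]-3-[8-(methoxymethoxy)-2,2-dimethyl-5-(3-methylbut-2-enyl)chroman-6-yl]propane-1,3-dione | COCOc1cc(OCC=C(C)C)cc(O)c1C(=O)CC(=O)c1cc(OCOC)c2c(c1CC=C(C)C)CCC(C)(C)O2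
F10 | step 17 | 5-(methoxymethoxy)-2-[8-(methoxymethoxy)-2,2-dimethyl-5-(3-methylbut-2-enyl)chroman-6-yl]-7-(3-methylbut-2-enyloxy)-4H-chromen-4-one | CC(C)=CCOc1cc(OCOC)c2c(=O)cc(-c3cc(OCOC)c4c(c3CC=C(C)C)CCC(C)(C)O4)oc2c1
F11 | step 17 | dimethyl {5-(methoxymethoxy)-2-[8-(methoxymethoxy)-2,2-dimethyl-5-(3-methylbut-2-enyl)chroman-6-yl]-7-(3-methylbut-2-enyloxy)-4-oxo-4H-chromen-3-yl}boronate | CC(C)=CCOc1cc(OCOC)c2c(=O)c(B(OC)OC)c(-c3cc(OCOC)c4c(c3CC=C(C)C)CCC(C)(C)O4)oc2c1
F12 | step 18 | 1-[2,4,6-trihydroxy-3-(2-methylbut-3-en-2-yl)phenyl]ethanone | CC(=O)c1c(O)cc(O)c(C(C)(C)C=C)c1O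
F13 | step 18 | 1-[2-hydroxy-4,6-bis(methoxymethoxy)-3-(2-methylbut-3-en-2-yl)phenyl]ethanone | CC(=O)c1c(OCOC)cc(OCOC)c(C(C)(C)C=C)c1O
F14 | step 18 | (2E)-1-[2-hydroxy-4,6-bis(methoxymethoxy)-3-(2-methylbut-3-en-2-yl)phenyl]-3-[8-(methoxymethoxy)-2,2-dimethyl-5-(3-methylbut-2-enyl)chroman-6-yl]prop-2-en-1-one | COCOc1cc(OCOC)c(C(C)(C)C=C)c(O)c1C(=O)/C=C/c1cc(OCOC)c2c(c1CC=C(C)C)CCC(C)(C)O2
F15 | step 18 | 3-hydroxy-5,7-bis(methoxymethoxy)-2-[8-(methoxymethoxy)-2,2-dimethyl-5-(3-methylbut-2-enyl)chroman-6-yl]-8-(2-methylbut-3-en-2-yl)-4H-chromen-4-one | C=CC(C)(C)c1c(OCOC)cc(OCOC)c2c(=O)c(O)c(-c3cc(OCOC)c4c(c3CC=C(C)C)CCC(C)(C)O4)oc12
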